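The cyclopentane ring is disconnected at C1–C2 and C4–C5 (daucane numbering: C1 methyl-bearing fusion carbon, C4 carbinol, C5 fusion CH, C6 ester carbon). In one pot the zinc homoenolate of 1-isopropylcyclopropanol (C2–C3–C4) adds to C1 of 3,6-dimethylcyclohepta-2,5-dienone and the resulting C5 enolate closes onto the C4 ketone; dehydration funnels the ketol to one enone. The step exploits that C1 is β and C5 α to the C6 carbonyl of the seven-membered ring and that the C4 oxygen is 1,3 to the C6 oxygen. The trans ring fusion, both carbinols and the epoxide are then set by hydroxyl-directed or stereospecific steps.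

Key step: step 6

Remarks on the chemistry:
- Daucane numbering is used for all bicyclic compounds: C1 (quaternary, CH3), C2, C3, C4 (carbinol, isopropyl), C5 (ring-fusion CH), C6 (oxygenated), C7, C8 (CH3), C9, C10. β is the face of the C1 methyl group, α the opposite face. The target is read as the 8α,9α-epoxy-4β-hydroxy-5αH-daucan-6α-yl ester.
- Racemic intermediates (4, 5, 6) are drawn as one enantiomer or without descriptor; the absolute configuration is introduced in step 6.
- Assumption: 2,5-dimethylphenol, methyl 2-methylpropanoate, 3,4-dimethoxybenzoyl chloride and all reagents are commercial; 1-isopropylcyclopropanol is made in step 5 (side branch).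

Step 1
Reactants: 1 2,5-dimethylphenol
Product: 2 (2,5-dimethylphenoxy)tri(propan-2-yl)silane
Conditions: TIPSCl, imidazole, DMF, rt
Reagents that add atoms: chlorotri(propan-2-yl)silane (TIPSCl), CC(C)[Si](Cl)(C(C)C)C(C)C
Why: Imidazole-promoted O-silylation should give an aryl silyl ether robust enough for dissolving-metal reduction, so that the phenol oxygen reappears as a regiodefined silyl enol ether; no stereocentre.

Step 2
Reactants: 2 (2,5-dimethylphenoxy)tri(propan-2-yl)silane
Product: 3 [(2,5-dimethylcyclohexa-1,4-dien-1-yl)oxy]tri(propan-2-yl)silane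
Conditions: Li, NH3(l), THF, t-BuOH, −78 to −33 °C; NH4Cl
Reagents that add atoms: none
Why: Birch reduction of an aryl ether should leave the oxygen and both methyl groups on the two residual double bonds, so the silyl enol ether C=C (future C6/C1) and the trisubstituted C=C (future C8=C9) are formed regiospecifically; no stereocentre.

Step 3
Reactants: 3 [(2,5-dimethylcyclohexa-1,4-dien-1-yl)oxy]tri(propan-2-yl)silane
Product: 4 racemic [(3,6-dimethylbicyclo[4.1.0]hept-3-en-1-yl)oxy]tri(propan-2-yl)silane
Conditions: Et2Zn, CH2I2, CH2Cl2, 0 °C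
Reagents that add atoms: diiodomethane, ICI
Why: Simmons–Smith cyclopropanation (Furukawa variant) with the electrophilic zinc carbenoid should be fastest at the electron-rich silyl enol ether double bond; the cis ring fusion is the only one possible and the product is racemic.

Step 4
Reactants: 4 racemic [(3,6-dimethylbicyclo[4.1.0]hept-3-en-1-yl)oxy]tri(propan-2-yl)silane
Product: 7 3,6-dimethylcyclohepta-2,5-dien-1-one, via cyclopropanol 5 (not isolated), via chloro ketone 6 (not isolated)
Conditions: TBAF, AcOH, THF, 0 °C; then FeCl3, DMF, 0 °C; then NaOAc, MeOH, rt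
Reagents that add atoms: none
Why: Oxidative ring expansion of a cyclopropanol: FeCl3 should generate the alkoxy radical, whose β-scission breaks the internal bond to the tertiary radical and gives the ring-expanded β-chloro ketone, and E1cB loss of HCl then gives the conjugated enone with the second double bond left out of conjugation; the stereocentres of 4 disappear.

Step 5
Reactants: 8 methyl 2-methylpropanoate
Product: 9 1-(propan-2-yl)cyclopropan-1-ol
Conditions: EtMgBr (2.2 equiv), Ti(OiPr)4 (10 mol %), Et2O, rt; aq. NH4Cl
Reagents that add atoms: ethylmagnesium bromide, CC[Mg]Br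
Why: Kulinkovich cyclopropanation: the low-valent titanium species formed from EtMgBr and Ti(OiPr)4 should transfer an ethane-1,2-diyl unit to the ester carbonyl; no stereocentre.

Step 6
Reactants: 7 3,6-dimethylcyclohepta-2,5-dien-1-one; 9 1-(propan-2-yl)cyclopropan-1-ol
Product: 13 (8aR)-6,8a-dimethyl-3-(propan-2-yl)-1,2,8,8a-tetrahydroazulen-4(5H)-one, via zinc homoenolate 10 (not isolated), via cis-fused ketol 11 (not isolated), via ketol mesylate 12 (not isolated)
Conditions: 9 (3 equiv), Et2Zn (1.5 equiv), toluene, 0 °C to rt; Cu(OTf)2 (5 mol %), (S)-1-mesityl-3-(1-hydroxy-4-methylpentan-2-yl)-4,5-dihydroimidazolium hexafluorophosphate (6 mol %; the enantiomer that gives the R centre is to be used), 7, Et2O, −30 to 0 °C; then Et3N, MsCl, 0 °C to rt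
Reagents that add atoms: none
Why: Proposed new method: Et2Zn should open 9 to the zinc homoenolate 10, whose alkyl group is passed to the chiral copper–carbene catalyst generated from Cu(OTf)2 and the imidazolinium salt and added 1,4 to the enantiotopic face of C1 of enone 7 that gives the R-configured quaternary centre (C1–C2 bond); the closest known reaction types are the copper–carbene-catalysed enantioselective conjugate addition of dialkylzinc reagents to 3-methylcycloalk-2-enones and the conjugate addition of cyclopropanol-derived zinc homoenolates to simple enones, which have not been combined on a β,β-disubstituted cyclic enone. The zinc enolate, formed regiospecifically at C5, should then attack the tethered C4 ketone in a 5-(enolexo)-exo-trig aldol that closes the cyclopentane ring (C4–C5 bond) and gives the cis-fused ketol 11 under chelate control. C1 is the only new stereocentre that is kept and the ligand sets it; C4 and C5 of 11 are erased on purpose by mesylation and E1cB elimination to enone 13, because a five-membered ring closed onto a ring enolate is cis-fused and the trans fusion is installed later (steps 8 and 9). The step needs 1,4- rather than 1,2-addition (soft organocopper, zinc alkyl inert to ketones), reaction at the enone and not at the isolated C8=C9 bond, and aldolisation through C5 rather than C7, which the conjugate addition secures by generating the enolate where it is needed. Elimination can only give the C4=C5 enone because C5–H is the one acidic hydrogen next to the leaving group.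

Step 7
Reactants: 13 (8aR)-6,8a-dimethyl-3-(propan-2-yl)-1,2,8,8a-tetrahydroazulen-4(5H)-one
Product: 14 (4R,8aR)-6,8a-dimethyl-3-(propan-2-yl)-1,2,4,5,8,8a-hexahydroazulen-4-ol (6β-OH)
Conditions: (S)-Me-CBS oxazaborolidine (20 mol %), catecholborane, toluene, −78 °C
Reagents that add atoms: none
Why: Corey–Bakshi–Shibata reduction with the alkenyl carbon as the large group should deliver hydride 1,2 to the α-face of C6 and give the R carbinol (6β-OH), a sense the substrate also favours because the pseudo-axial C1 methyl group shields the β-face; catecholborane should leave the C8=C9 alkene untouched.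

Step 8
Reactants: 14 (4R,8aR)-6,8a-dimethyl-3-(propan-2-yl)-1,2,4,5,8,8a-hexahydroazulen-4-ol
Product: 15 4β,5β-epoxide of 14 (oxirane oxygen syn to the 6β-OH and to the C1 methyl group)
Conditions: VO(acac)2 (2 mol %), t-BuOOH (1.1 equiv), CH2Cl2, 0 °C
Reagents that add atoms: tert-butyl hydroperoxide, CC(C)(C)OO
Why: Hydroxyl-directed epoxidation of the allylic tetrasubstituted C4=C5 bond should deliver oxygen syn to the 6β-OH, which sets the 4β-oxygen, and should be much faster than attack on the homoallylic C8=C9 bond.

Step 9
Reactants: 15 4β,5β-epoxide of 14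
Product: 16 (3R,3aR,8aR)-3-hydroxy-6,8a-dimethyl-3-(propan-2-yl)-1,2,3,3a,8,8a-hexahydroazulen-4(5H)-one (trans-fused ketol, 4β-OH, 5α-H)
Conditions: ZnBr2, CH2Cl2, 0 °C
Reagents that add atoms: none
Why: Semipinacol rearrangement of a 2,3-epoxy alcohol: with zinc bridging the syn hydroxyl and oxirane oxygens the C5–O bond should ionise with concerted 1,2-shift of the antiperiplanar C6–H (α) to the α-face of C5, so H-5 ends anti to the retained 4β-oxygen (trans ring fusion) and C6 becomes the ketone; the ring carbon C7 is gauche to the breaking bond and should not migrate.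

Step 10
Reactants: 16 trans-fused ketol
Product: 17 (3R,3aS,4S,8aR)-6,8a-dimethyl-3-(propan-2-yl)-1,2,3,3a,4,5,8,8a-octahydroazulene-3,4-diol (jaeschkeanadiol; 4β-OH, 6α-OH)
Conditions: Me4NBH(OAc)3, MeCN/AcOH, −20 °C
Reagents that add atoms: none
Why: Evans–Saksena reduction: the acetoxyborohydride bound to the 4β-hydroxyl should deliver hydride intramolecularly to the β-face of the C6 ketone and give the 1,3-anti diol (6α-OH).

Step 11
Reactants: 17 jaeschkeanadiol
Product: 18 8α,9α-epoxyjaeschkeanadiol
Conditions: VO(acac)2 (5 mol %), t-BuOOH, CH2Cl2, 0 °C to rt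
Reagents that add atoms: tert-butyl hydroperoxide, CC(C)(C)OO
Why: Hydroxyl-directed epoxidation of the homoallylic trisubstituted C8=C9 bond should place the oxirane oxygen syn to the 6α-OH (8α,9α), the tertiary 4β-OH being too remote to compete.

Step 12
Reactants: 18 8α,9α-epoxyjaeschkeanadiol; 19 3,4-dimethoxybenzoyl chloride
Product: 20 8α,9α-epoxy-4β-hydroxy-5αH-daucan-6α-yl 3,4-dimethoxybenzoate (target)
Conditions: Et3N, DMAP (cat.), CH2Cl2, 0 °C to rt
Reagents that add atoms: none
Why: DMAP-catalysed acylation (nucleophilic catalysis) should esterify only the secondary 6α-OH, the hindered tertiary 4β-OH and the epoxide being inert under these basic conditions; no stereocentre is touched.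

Compound list
1 | 2,5-dimethylphenol | Cc1ccc(C)c(O)c1 | starting material
2 | (2,5-dimethylphenoxy)tri(propan-2-yl)silane | Cc1ccc(C)c(O[Si](C(C)C)(C(C)C)C(C)C)c1 | intermediate
3 | [(2,5-dimethylcyclohexa-1,4-dien-1-yl)oxy]tri(propan-2-yl)silane | CC1=C(O[Si](C(C)C)(C(C)C)C(C)C)CC(C)=CC1 | intermediate
4 | racemic cis-fused [(3,6-dimethylbicyclo[4.1.0]hept-3-en-1-yl)oxy]tri(propan-2-yl)silane (one enantiomer drawn) | C[C@]12C[C@@]1(O[Si](C(C)C)(C(C)C)C(C)C)CC(C)=CC2 | intermediate
5 | racemic 3,6-dimethylbicyclo[4.1.0]hept-3-en-1-ol (not isolated; one enantiomer drawn) | C[C@]12C[C@@]1(O)CC(C)=CC2 | intermediate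
6 | racemic 3-chloro-3,6-dimethylcyclohept-5-en-1-one (not isolated) | CC1(Cl)CC=C(C)CC(=O)C1 | intermediate
7 | 3,6-dimethylcyclohepta-2,5-dien-1-one | CC1=CC(=O)CC(C)=CC1 | intermediate
8 | methyl 2-methylpropanoate | COC(=O)C(C)C | starting material
9 | 1-(propan-2-yl)cyclopropan-1-ol | CC(C)C1(O)CC1 | intermediate
10 | bis(4-methyl-3-oxopentyl)zinc, the zinc homoenolate (not isolated) | CC(C)C(=O)CC[Zn]CCC(=O)C(C)C | intermediate
11 | cis-fused ketol, present as its zinc alkoxide (not isolated; 1β-CH3, 5β-H, 4α-OH) | O=C1CC(C)=CC[C@@]2(C)CC[C@](O)(C(C)C)[C@@H]12 | intermediate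
12 | methanesulfonate of 11 (not isolated) | O=C1CC(C)=CC[C@@]2(C)CC[C@](OS(C)(=O)=O)(C(C)C)[C@@H]12 | intermediate
13 | (8aR)-6,8a-dimethyl-3-(propan-2-yl)-1,2,8,8a-tetrahydroazulen-4(5H)-one | CC(C)C1=C2C(=O)CC(C)=CC[C@@]2(C)CC1 | intermediate
14 | (4R,8aR)-6,8a-dimethyl-3-(propan-2-yl)-1,2,4,5,8,8a-hexahydroazulen-4-ol | O[C@@H]1CC(C)=CC[C@@]2(C)CCC(C(C)C)=C12 | intermediate
15 | 4β,5β-epoxy-dauc-8-en-6β-ol (epoxy alcohol) | O[C@@H]1CC(C)=CC[C@@]2(C)CC[C@]3(C(C)C)O[C@]123 | intermediate
16 | (3R,3aR,8aR)-3-hydroxy-6,8a-dimethyl-3-(propan-2-yl)-1,2,3,3a,8,8a-hexahydroazulen-4(5H)-one | O=C1CC(C)=CC[C@@]2(C)CC[C@@](O)(C(C)C)[C@H]12 | intermediate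
17 | (3R,3aS,4S,8aR)-6,8a-dimethyl-3-(propan-2-yl)-1,2,3,3a,4,5,8,8a-octahydroazulene-3,4-diol (jaeschkeanadiol) | O[C@H]1CC(C)=CC[C@@]2(C)CC[C@@](O)(C(C)C)[C@H]12 | intermediate
18 | 8α,9α-epoxyjaeschkeanadiol | O[C@H]2C[C@@]3(C)O[C@H]3C[C@@]3(C)CC[C@@](O)(C(C)C)[C@H]23 | intermediate
19 | 3,4-dimethoxybenzoyl chloride | COc1ccc(C(=O)Cl)cc1OC | starting material
20 | 8α,9α-epoxy-4β-hydroxy-5αH-daucan-6α-yl 3,4-dimethoxybenzoate (CNP0251065.1) | COc1ccc(C(=O)O[C@H]2C[C@@]3(C)O[C@H]3C[C@@]3(C)CC[C@@](O)(C(C)C)[C@H]23)cc1OC | target

Total step count: 12. Longest linear sequence: 11 steps (steps 1–4 and 6–12; step 5 is a one-step side branch).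

Steps most likely to fail

Step 6 (Proposed new method). What may go wrong: the chelated zinc homoenolate may transfer too slowly to copper or add too slowly to the β,β-disubstituted enone; 7 may be enolised at its doubly allylic C10 or allylic C7 position; the ligand may discriminate the faces poorly. The fallback uses known chemistry, sets out from 7 and returns at 13, and builds the two bonds stepwise. Hydrozirconation of tert-butyl(dimethyl)[(4-methylpent-1-en-3-yl)oxy]silane F1 (from commercial 4-methylpent-1-en-3-ol, TBSCl and imidazole) with Cp2Zr(H)Cl gives an alkylzirconocene. Its copper-catalysed enantioselective conjugate addition to 7 (chiral phosphoramidite ligand), a known way to build quaternary centres on 3-methylcycloalkenones, should give (3R)-3-[3-(tert-butyldimethylsilyloxy)-4-methylpentyl]-3,6-dimethylcyclohept-5-en-1-one F2. TBAF should give (3R)-3-(3-hydroxy-4-methylpentyl)-3,6-dimethylcyclohept-5-en-1-one F3, and Dess–Martin oxidation (3R)-3,6-dimethyl-3-(4-methyl-3-oxopentyl)cyclohept-5-en-1-one F4. Aldol condensation (KOH, MeOH) should then close C4–C5 and give 13; the competing aldol through C3 onto C6 gives a bridged ketol that cannot dehydrate without forming a bridgehead alkene, so it reverts.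

Step 9. What may go wrong: the epoxide may ionise at C4 (an unassisted tertiary cation) instead of C5, followed by elimination or migration of a C5 substituent; the product ketol may also lose water under the Lewis acid. The fallback sets out from 15 and returns at 16. Dess–Martin oxidation of 15 should give 4β,5β-epoxy-dauc-8-en-6-one F5. SmI2 (THF/MeOH, −78 °C) should cleave reductively the only C–O bond α to the ketone (C5–O), which is regiospecific. Protonation of the samarium enolate and, if needed, equilibration through the enol should give the trans-fused ketol 16; its C5 epimer would carry the isopropyl group on the concave face of a cis-fused bicycle and is expected to be less stable.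

Step 4. What may go wrong: the skipped C8=C9 double bond may migrate into conjugation during the chloride elimination, or the external cyclopropane bond may be cleaved instead of the internal one. The fallback sets out from 3 and returns at 7. Dibromocarbene (CHBr3, KOt-Bu, pentane, 0 °C) should add to the silyl enol ether double bond of 3 to give 7,7-dibromo-3,6-dimethyl-1-[tri(propan-2-yl)silyloxy]bicyclo[4.1.0]hept-3-ene F6. Warming should trigger electrocyclic ring opening with loss of the silyl bromide to give 2-bromo-3,6-dimethylcyclohepta-2,5-dien-1-one F7. Hydrodebromination with Bu3SnH and Pd(PPh3)4 should give 7.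

Further compounds
F1 | step 6 | tert-butyl(dimethyl)[(4-methylpent-1-en-3-yl)oxy]silane | C=CC(O[Si](C)(C)C(C)(C)C)C(C)C
F2 | step 6 | (3R)-3-[3-(tert-butyldimethylsilyloxy)-4-methylpentyl]-3,6-dimethylcyclohept-5-en-1-one | CC(C)C(O[Si](C)(C)C(C)(C)C)CC[C@]1(C)CC=C(C)CC(=O)C1
F3 | step 6 | (3R)-3-(3-hydroxy-4-methylpentyl)-3,6-dimethylcyclohept-5-en-1-one | CC(C)C(O)CC[C@]1(C)CC=C(C)CC(=O)C1
F4 | step 6 | (3R)-3,6-dimethyl-3-(4-methyl-3-oxopentyl)cyclohept-5-en-1-one | CC(C)C(=O)CC[C@]1(C)CC=C(C)CC(=O)C1
F5 | step 9 | 4β,5β-epoxy-dauc-8-en-6-one | O=C1CC(C)=CC[C@@]2(C)CC[C@]3(C(C)C)O[C@]123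
F6 | step 4 | racemic 7,7-dibromo-3,6-dimethyl-1-[tri(propan-2-yl)silyloxy]bicyclo[4.1.0]hept-3-ene (one enantiomer drawn) | C[C@]12C(Br)(Br)[C@@]1(O[Si](C(C)C)(C(C)C)C(C)C)CC(C)=CC2
F7 | step 4 | 2-bromo-3,6-dimethylcyclohepta-2,5-dien-1-one | CC1=C(Br)C(=O)CC(C)=CC1
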